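**Retrosynthetic overview**
- Last bond: the ester between the primary hydroxyl of the hydroxy lactone diacid core and C1 of (R)-malic acid, made without protecting groups by opening O-trifluoroacetyl-(R)-malic anhydride.
- Core: as in the biosynthesis (acyl thioester plus 2-oxoglutarate), the bond between the acyl α-carbon and the keto carbon is made by a chiral copper-catalysed thioester enol silane aldol that sets both core stereocentres in one event.
- Only ring: the γ-lactone, closed straight after the aldol by attack of the new tertiary hydroxyl on the γ-ester.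
- Thioester donor: from ring opening of 12-dodecanolide with ethanethiol.

Assumption: the SMILES is read as R at the malate carbinol carbon, R at the side-chain methine and R at the lactone quaternary carbon (chain and lactone oxygen syn along the succinate backbone); 12-dodecanolide, dimethyl 2-oxoglutarate and (R)-malic acid are taken as catalogue items.

**Route**

Step 1
Reactants: 1 oxacyclotridecan-2-one (12-dodecanolide)
Product: 2 S-ethyl 12-hydroxydodecanethioate
Conditions: AlMe3 (2.0 equiv), EtSH (2.2 equiv), CH2Cl2, 0 → 23 °C; 1 M HCl work-up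
Reagents that add atoms: ethanethiol, CCS
Why: Weinreb-type aluminium thiolate transacylation, in which Me2AlSEt formed in the flask adds to the lactone carbonyl and the strong Al–O bond drives ring opening to the thioester; the 13-membered ring does not re-close on work-up.

Step 2
Reactants: 2 S-ethyl 12-hydroxydodecanethioate
Product: 3 (Z)-1-(ethylsulfanyl)-1,12-bis(trimethylsilyloxy)dodec-1-ene
Conditions: TMSCl (3 equiv, present from the start), LDA (2.3 equiv), THF, −78 → 0 °C; pentane, filtration, used crude
Reagents that add atoms: chlorotrimethylsilane, C[Si](C)(C)Cl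
Why: Enol silane formation by kinetic LDA deprotonation of the thioester with internal O-silylation, which places the chain trans to OSiMe3 (Z by CIP because sulfur outranks oxygen) and caps the alkoxide as its trimethylsilyl ether in the same operation.

Step 3
Reactants: 3 (Z)-1-(ethylsulfanyl)-1,12-bis(trimethylsilyloxy)dodec-1-ene (1.3 equiv); 4 dimethyl 2-oxopentanedioate (dimethyl 2-oxoglutarate)
Product: 7 methyl (2R)-2-[(2R)-1-(ethylsulfanyl)-12-hydroxy-1-oxododecan-2-yl]-5-oxooxolane-2-carboxylate, via bis-silyl aldol adduct 5 (not isolated), via hydroxy diester 6 (not isolated)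
Conditions: Cu(OTf)2 (10 mol %), (R,R)-tBu-box [2,2'-(propane-2,2-diyl)bis((4R)-4-tert-butyl-4,5-dihydro-1,3-oxazole), 11 mol %], THF, −78 °C, 24 h; then 1 M HCl, THF, 23 °C; then TsOH·H2O (5 mol %), CH2Cl2, 23 °C
Reagents that add atoms: none
Why: Evans-type Mukaiyama aldol of a thioester enol silane to an α-keto ester on a divalent copper bis(oxazoline) complex, not yet reported for a 2-oxoglutarate, followed by acid desilylation and γ-lactonization. The keto ester chelates square-planar copper through its 1,2-dicarbonyl unit and the tert-butyl group of the (R,R) ligand blocks the si face, so attack on the re face gives R at the quaternary carbon. The open antiperiplanar transition state keeps the alkyl chain away from the chelate ring, giving the syn adduct (R at the methine), which is the diastereomer reported for α-alkyl thioester enol silanes with pyruvates; the sense for this substrate is taken from that precedent.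

Step 4
Reactants: 7 methyl (2R)-2-[(2R)-1-(ethylsulfanyl)-12-hydroxy-1-oxododecan-2-yl]-5-oxooxolane-2-carboxylate
Product: 9 (2R)-2-[(1R)-1-carboxy-11-hydroxyundecyl]-5-oxooxolane-2-carboxylic acid, via seco triacid 8 (not isolated)
Conditions: LiOH (6 equiv), THF/H2O (3:1), 0 → 23 °C; then 2 M HCl to pH 1, 40 °C
Reagents that add atoms: lithium hydroxide, [Li+].[OH-]; water, O
Why: Saponification of the thioester (assisted by the neighbouring carboxylate through a transient succinic-type anhydride), the methyl ester and the lactone gives a tricarboxylate that can no longer epimerize at the methine, and acidification re-closes the γ-lactone from the tertiary alcohol and the γ-acid.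

Step 5
Reactants: 9 (2R)-2-[(1R)-1-carboxy-11-hydroxyundecyl]-5-oxooxolane-2-carboxylic acid; 10 (R)-malic acid (3 equiv)
Product: 13 (2R)-2-[(1R)-1-carboxy-11-{[(2R)-3-carboxy-2-hydroxypropanoyl]oxy}undecyl]-5-oxooxolane-2-carboxylic acid, via trifluoroacetoxysuccinic anhydride 11 (not isolated), via trifluoroacetate ester 12 (not isolated)
Conditions: 10, (CF3CO)2O, 0 → 23 °C, then evaporate to dryness; 9, THF (1 M), 45 °C, 24 h; then H2O/THF (1:1), 23 °C, 6 h
Reagents that add atoms: none
Why: Regioselective alcoholysis of a cyclic anhydride, in which the primary alcohol of 9 opens the O-trifluoroacetyl anhydride at the carbonyl next to the electron-poor trifluoroacetoxy-bearing carbon to give the 1-ester 4-acid; the free acids of 9 form only mixed anhydrides that revert in water, and water cleaves the labile trifluoroacetate without base, so the malate centre is never deprotonated.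

**Compound list**

1 | oxacyclotridecan-2-one (12-dodecanolide) | O=C1CCCCCCCCCCCO1 | starting material
2 | S-ethyl 12-hydroxydodecanethioate | CCSC(=O)CCCCCCCCCCCO | intermediate
3 | (Z)-1-(ethylsulfanyl)-1,12-bis(trimethylsilyloxy)dodec-1-ene | CCS/C(O[Si](C)(C)C)=C\CCCCCCCCCCO[Si](C)(C)C | intermediate
4 | dimethyl 2-oxopentanedioate (dimethyl 2-oxoglutarate) | COC(=O)CCC(=O)C(=O)OC | starting material
5 | dimethyl (2R)-2-[(2R)-1-(ethylsulfanyl)-1-oxo-12-(trimethylsilyloxy)dodecan-2-yl]-2-(trimethylsilyloxy)pentanedioate | C[Si](C)(C)OCCCCCCCCCC[C@@H](C(=O)SCC)[C@@](O[Si](C)(C)C)(C(=O)OC)CCC(=O)OC | intermediate (not isolated)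
6 | dimethyl (2R)-2-[(2R)-1-(ethylsulfanyl)-12-hydroxy-1-oxododecan-2-yl]-2-hydroxypentanedioate | OCCCCCCCCCC[C@@H](C(=O)SCC)[C@@](O)(C(=O)OC)CCC(=O)OC | intermediate (not isolated)
7 | methyl (2R)-2-[(2R)-1-(ethylsulfanyl)-12-hydroxy-1-oxododecan-2-yl]-5-oxooxolane-2-carboxylate | OCCCCCCCCCC[C@@H](C(=O)SCC)[C@@]1(C(=O)OC)CCC(=O)O1 | intermediate
8 | (2R,3R)-2-(2-carboxyethyl)-2-hydroxy-3-(10-hydroxydecyl)butanedioic acid | OCCCCCCCCCC[C@@H](C(=O)O)[C@@](O)(C(=O)O)CCC(=O)O | intermediate (not isolated)
9 | (2R)-2-[(1R)-1-carboxy-11-hydroxyundecyl]-5-oxooxolane-2-carboxylic acid | OCCCCCCCCCC[C@@H](C(=O)O)[C@@]1(C(=O)O)CCC(=O)O1 | intermediate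
10 | (R)-malic acid [(2R)-2-hydroxybutanedioic acid] | O=C(O)C[C@@H](O)C(=O)O | starting material
11 | (3R)-2,5-dioxooxolan-3-yl trifluoroacetate | O=C1C[C@@H](OC(=O)C(F)(F)F)C(=O)O1 | intermediate (not isolated)
12 | (2R)-2-[(1R)-1-carboxy-11-{[(2R)-3-carboxy-2-(trifluoroacetoxy)propanoyl]oxy}undecyl]-5-oxooxolane-2-carboxylic acid | O=C(O)C[C@@H](OC(=O)C(F)(F)F)C(=O)OCCCCCCCCCC[C@@H](C(=O)O)[C@@]1(C(=O)O)CCC(=O)O1 | intermediate (not isolated)
13 | (2R)-2-[(1R)-1-carboxy-11-{[(2R)-3-carboxy-2-hydroxypropanoyl]oxy}undecyl]-5-oxooxolane-2-carboxylic acid | O=C(O)C[C@@H](O)C(=O)OCCCCCCCCCC[C@@H](C(=O)O)[C@@]1(C(=O)O)CCC(=O)O1 | target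

**Step count and risks**

Total step count: 5. Longest linear sequence: 5 steps (1 → 2 → 3 → 7 → 9 → 13).

The three steps most likely to fail:

Step 3. The copper aldol has no precedent with a 2-oxoglutarate (the γ-ester may compete for copper) or with a long-chain enol silane that cannot be distilled, so enantioselectivity and syn:anti ratio may both fall short. The fallback gives up catalyst control and resolves. Setting out from 3 and 4, the aldol is run with Cu(OTf)2 and achiral 2,2'-bipyridine, which should keep the chelate-controlled syn preference but gives both mirror-image series. Thus 5 forms together with its mirror image dimethyl (2S)-2-[(2S)-1-(ethylsulfanyl)-1-oxo-12-(trimethylsilyloxy)dodecan-2-yl]-2-(trimethylsilyloxy)pentanedioate F1, acid gives 6 together with dimethyl (2S)-2-[(2S)-1-(ethylsulfanyl)-12-hydroxy-1-oxododecan-2-yl]-2-hydroxypentanedioate F2, and lactonization gives 7 together with methyl (2S)-2-[(2S)-1-(ethylsulfanyl)-12-hydroxy-1-oxododecan-2-yl]-5-oxooxolane-2-carboxylate F3. Preparative supercritical-fluid chromatography on an amylose tris(3,5-dimethylphenylcarbamate) phase removes F3, and the route is rejoined at 7.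

Step 4. Hydroxide may epimerize the methine before the thioester is cleaved, or trigger retro-aldol cleavage once the lactone is open. The fallback unmasks the acids stepwise without base. Setting out from 7, AgOCOCF3 in THF/H2O at 23 °C (thiophilic activation by monovalent silver) hydrolyses only the thioester to (2R)-12-hydroxy-2-[(2R)-2-(methoxycarbonyl)-5-oxooxolan-2-yl]dodecanoic acid F4. The methyl ester is then hydrolysed in 3 M HCl/1,4-dioxane at 60 °C, where the lactone stays closed and no enolizable thioester remains, and the route is rejoined at 9.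

Step 5. The free acids of 9 may consume the anhydride, close to a cyclic anhydride of the core and give oligoesters, and acylation of a precious alcohol in solution may be slow. The fallback masks the core acids first. Setting out from 9, BnBr and KHCO3 in DMF alkylate both carboxylates to benzyl (2R)-2-[(2R)-1-(benzyloxy)-12-hydroxy-1-oxododecan-2-yl]-5-oxooxolane-2-carboxylate F5. Anhydride 11, made from 10 as in step 5 and freed from trifluoroacetic acid, then acylates the hydroxyl in THF to (3R)-4-({(11R)-12-(benzyloxy)-11-[(2R)-2-[(benzyloxy)carbonyl]-5-oxooxolan-2-yl]-12-oxododecyl}oxy)-4-oxo-3-(trifluoroacetoxy)butanoic acid F6. Water converts this to (3R)-4-({(11R)-12-(benzyloxy)-11-[(2R)-2-[(benzyloxy)carbonyl]-5-oxooxolan-2-yl]-12-oxododecyl}oxy)-3-hydroxy-4-oxobutanoic acid F7, and H2 with Pd/C in EtOAc removes both benzyl esters, rejoining the route at 13.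

**Further compounds**

F1 | step 3 | dimethyl (2S)-2-[(2S)-1-(ethylsulfanyl)-1-oxo-12-(trimethylsilyloxy)dodecan-2-yl]-2-(trimethylsilyloxy)pentanedioate | C[Si](C)(C)OCCCCCCCCCC[C@H](C(=O)SCC)[C@](O[Si](C)(C)C)(C(=O)OC)CCC(=O)OC
F2 | step 3 | dimethyl (2S)-2-[(2S)-1-(ethylsulfanyl)-12-hydroxy-1-oxododecan-2-yl]-2-hydroxypentanedioate | OCCCCCCCCCC[C@H](C(=O)SCC)[C@](O)(C(=O)OC)CCC(=O)OC
F3 | step 3 | methyl (2S)-2-[(2S)-1-(ethylsulfanyl)-12-hydroxy-1-oxododecan-2-yl]-5-oxooxolane-2-carboxylate | OCCCCCCCCCC[C@H](C(=O)SCC)[C@]1(C(=O)OC)CCC(=O)O1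
F4 | step 4 | (2R)-12-hydroxy-2-[(2R)-2-(methoxycarbonyl)-5-oxooxolan-2-yl]dodecanoic acid | OCCCCCCCCCC[C@@H](C(=O)O)[C@@]1(C(=O)OC)CCC(=O)O1
F5 | step 5 | benzyl (2R)-2-[(2R)-1-(benzyloxy)-12-hydroxy-1-oxododecan-2-yl]-5-oxooxolane-2-carboxylate | OCCCCCCCCCC[C@@H](C(=O)OCc1ccccc1)[C@@]1(C(=O)OCc2ccccc2)CCC(=O)O1
F6 | step 5 | (3R)-4-({(11R)-12-(benzyloxy)-11-[(2R)-2-[(benzyloxy)carbonyl]-5-oxooxolan-2-yl]-12-oxododecyl}oxy)-4-oxo-3-(trifluoroacetoxy)butanoic acid | O=C(O)C[C@@H](OC(=O)C(F)(F)F)C(=O)OCCCCCCCCCC[C@@H](C(=O)OCc1ccccc1)[C@@]1(C(=O)OCc2ccccc2)CCC(=O)O1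
F7 | step 5 | (3R)-4-({(11R)-12-(benzyloxy)-11-[(2R)-2-[(benzyloxy)carbonyl]-5-oxooxolan-2-yl]-12-oxododecyl}oxy)-3-hydroxy-4-oxobutanoic acid | O=C(O)C[C@@H](O)C(=O)OCCCCCCCCCC[C@@H](C(=O)OCc1ccccc1)[C@@]1(C(=O)OCc2ccccc2)CCC(=O)O1
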